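## Retrosynthetic overview

- Target 18 ⇐ desilylation and Steglich acylation of bis-silylated (−)-lariciresinol 15 with (2R)-2-methylbutanoic acid; 15 ⇐ borane reduction of oxolane acid 14 ⇐ hydrogenolysis of the benzylic lactone C–O bond of the cis-fused furofuranone 13.
- 13 ⇐ mixed acetal 10 by an intramolecular oxocarbenium / lactone silyl ketene acetal cyclisation that closes the oxolane through its C2–C3 bond; 10 ⇐ hydroxymethyl lactone 8 + acetal 9; 8 ⇐ Evans syn aldol/lactonisation of imide 5 with aldehyde 2.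
- Enabling feature: oxolane C2 is benzylic and bonded to ring O1 and to a 4-oxygenated aryl ring, so it can be an oxocarbenium carbon. C3 bears the exocyclic CH2O carbon, which at the carboxyl level makes C3 an enolate carbon. The cis pair CH2O (on C3) / ArCH2 (on C4) can be tied into a temporary γ-lactone through a temporary benzylic oxygen that hydrogenolysis later removes.
- Ring order: γ-lactone (step 3), then the oxolane (step 7, giving a cis-fused 3,7-dioxabicyclo[3.3.0]octan-2-one), then the lactone ring is opened (step 8).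

Key step: step 7

Remark: vanillin, (4R)-4-benzyl-1,3-oxazolidin-2-one, methyl 4-chloro-4-oxobutanoate and (2R)-2-methylbutanoic acid are taken as commercial. Oxolane positions are O1, C2 (aryl), C3 (CH2O), C4 (ArCH2), C5. Ar = 3-methoxy-4-(triisopropylsilyloxy)phenyl.

## Route

Step 1
Reactants: 1 vanillin (4-hydroxy-3-methoxybenzaldehyde)
Product: 2 3-methoxy-4-(triisopropylsilyloxy)benzaldehyde
Conditions: TIPSCl (1.2 equiv), imidazole (2.5 equiv), DMF, rt
Reagents that add atoms: triisopropylsilyl chloride CC(C)[Si](Cl)(C(C)C)C(C)C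
Why: Imidazole-promoted silyl ether formation masks the phenol with a group that should survive boron aldol, hydride, Lewis acid and hydrogenolysis conditions and leave with fluoride at the end.

Step 2
Reactants: 3 (4R)-4-benzyl-1,3-oxazolidin-2-one; 4 methyl 4-chloro-4-oxobutanoate
Product: 5 methyl 4-[(4R)-4-benzyl-2-oxo-1,3-oxazolidin-3-yl]-4-oxobutanoate
Conditions: n-BuLi (1.0 equiv), THF, −78 °C; then 4, −78 to 0 °C
Reagents that add atoms: none
Why: N-Acylation of the lithiated oxazolidinone by the acid chloride (far more reactive than the methyl ester) puts the Evans auxiliary on the four-carbon unit that becomes C3, C4, C5 and the exocyclic CH2O carbon of the oxolane.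

Step 3
Reactants: 5 methyl 4-[(4R)-4-benzyl-2-oxo-1,3-oxazolidin-3-yl]-4-oxobutanoate; 2 3-methoxy-4-(triisopropylsilyloxy)benzaldehyde
Product: 7 (4R)-4-benzyl-3-{[(2R,3R)-2-Ar-5-oxooxolan-3-yl]carbonyl}-1,3-oxazolidin-2-one (trans-lactone imide), via syn-aldol adduct 6 (not isolated)
Conditions: Bu2BOTf (1.1 equiv), iPr2NEt (1.2 equiv), CH2Cl2, −78 to 0 °C; 2, −78 to 0 °C; pH 7 buffer, MeOH, 30% H2O2, 0 °C; then PPTS (cat.), CH2Cl2, rt
Reagents that add atoms: none
Why: Evans syn aldol reaction: the Z-boron enolate reacts through a Zimmerman–Traxler chair on the face left open by the (R)-benzyl auxiliary to set the (R,R)-syn pair (future oxolane C4 and the temporary benzylic C–O centre), and the benzylic hydroxyl then lactonises onto the methyl ester (5-exo-trig acyl substitution), which turns syn into the trans-lactone.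

Step 4
Reactants: 7 trans-lactone imide
Product: 8 (4S,5R)-4-(hydroxymethyl)-5-Ar-oxolan-2-one
Conditions: NaBH4 (4 equiv), THF–H2O 4:1, 0 °C to rt
Reagents that add atoms: none
Why: Reductive auxiliary cleavage with NaBH4 in wet THF should reduce the exocyclic N-acyl oxazolidinone carbonyl, which is more electrophilic than the γ-lactone, to the primary alcohol without touching either stereocentre.

Step 5
Reactants: 2 3-methoxy-4-(triisopropylsilyloxy)benzaldehyde
Product: 9 4-(dimethoxymethyl)-2-methoxy-1-(triisopropylsilyloxy)benzene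
Conditions: HC(OMe)3 (as solvent), PPTS (cat.), rt; Et3N quench
Reagents that add atoms: trimethyl orthoformate COC(OC)OC
Why: Acid-catalysed acetalisation with the orthoformate as methoxy source and water scavenger converts the aldehyde into the acetal needed for acetal exchange.

Step 6
Reactants: 8 (4S,5R)-4-(hydroxymethyl)-5-Ar-oxolan-2-one; 9 4-(dimethoxymethyl)-2-methoxy-1-(triisopropylsilyloxy)benzene
Product: 10 (4S,5R)-4-{[methoxy(Ar)methoxy]methyl}-5-Ar-oxolan-2-one (mixed acetal; both acetal epimers)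
Conditions: 9 (3 equiv), PPTS (5 mol%), toluene, 40 °C, reduced pressure (removal of MeOH); Et3N quench; Et3N-deactivated silica
Reagents that add atoms: none
Why: Acid-catalysed transacetalisation, driven by removal of methanol and by excess 9, attaches the second aryl unit through oxygen as a mixed acetal whose acetal carbon becomes planar in the next step, so its configuration is of no consequence.

Step 7
Reactants: 10 mixed acetal
Product: 13 (3R,3aS,6R,6aR)-3,6-bis-Ar-tetrahydro-1H,3H-furo[3,4-c]furan-1-one (cis-fused; both aryl groups exo), via silyl ketene acetal 11 (not isolated), via oxocarbenium triflate 12 (not isolated)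
Conditions: Et3N (1.5 equiv), TMSOTf (1.3 equiv), CH2Cl2, 0 °C; then TMSOTf (0.5 equiv), −78 to −40 °C; aq. NaHCO3
Reagents that add atoms: none
Why: Soft enolisation (TMSOTf/Et3N) turns the γ-lactone into its silyl ketene acetal 11, and the small excess of TMSOTf then removes the methoxy group of the acetal as MeOSiMe3 to give the aryl-stabilised E-oxocarbenium ion 12, whose carbon is attacked by the ketene-acetal carbon to forge the oxolane C2–C3 bond and release TMSOTf. The closest known reaction types are the intramolecular Mukaiyama aldol-type addition of silyl ketene acetals to acetals and the oxocarbenium/enolate recombination that operates in Lewis-acid [1,3] O-to-C ring contractions of cyclic vinyl acetals. The oxolane closes in a 5-(enolexo)-endo-trig mode, with the oxocarbenium C=O inside and the enol C=C outside the new ring. The new centre C3 is fixed by the tether, since the CH2O arm on the adjacent lactone carbon can only reach its own face of the planar ketene acetal, so only the cis-fused bicycle can form and the carboxyl carbon on C3 ends up cis to the aryl-bearing carbon on C4; the new centre C2 should take the exo (2,3-trans) configuration because in the E-oxocarbenium the aryl group avoids eclipsing the silyloxy-bearing ketene-acetal carbon and the concave face, and reversible ionisation of the benzylic C2–O bond can only reinforce this more stable isomer. The step needs C- over O-alkylation and ionisation of the acetal rather than of the benzylic lactone C–O bond; an O-alkylated seven-membered ketene acetal would re-ionise and funnel to the C–C bonded lactone, and the acetal ionises far faster than the lactone at −78 °C.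

Step 8
Reactants: 13 cis-fused furofuranone
Product: 14 (2R,3R,4S)-2-Ar-4-(Ar-methyl)oxolane-3-carboxylic acid
Conditions: H2 (1 atm), 10% Pd/C, Et3N (1.2 equiv), EtOAc–MeOH, rt; dilute citric acid work-up
Reagents that add atoms: none
Why: Hydrogenolysis of a benzylic C–O bond: the lactone C–O bond is a benzylic ester linkage and should be cleaved much faster than the benzylic ether C–O bond of the oxolane (the amine additive further suppresses ether cleavage), which opens the temporary ring, erases the temporary stereocentre as ArCH2 and leaves the three oxolane centres untouched.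

Step 9
Reactants: 14 oxolane-3-carboxylic acid
Product: 15 [(2R,3S,4S)-2-Ar-4-(Ar-methyl)oxolan-3-yl]methanol (bis-TIPS ether of (−)-lariciresinol)
Conditions: BH3·THF (3 equiv), THF, 0 °C to rt; MeOH quench
Reagents that add atoms: none
Why: Borane reduction of a carboxylic acid (chemoselective via the acyloxyborane) should give the primary alcohol without epimerising C3.

Step 10
Reactants: 15 bis-TIPS ether of (−)-lariciresinol; 16 (2R)-2-methylbutanoic acid
Product: 17 [(2R,3S,4S)-2-Ar-4-(Ar-methyl)oxolan-3-yl]methyl (2R)-2-methylbutanoate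
Conditions: 16 (1.3 equiv), DIC (1.4 equiv), DMAP (0.1 equiv), CH2Cl2, 0 °C to rt
Reagents that add atoms: none
Why: Steglich esterification (carbodiimide activation with DMAP catalysis) of the only free hydroxyl at low temperature should proceed without epimerising the α-stereocentre of the acid, which comes unchanged from 16.

Step 11
Reactants: 17 bis-TIPS ester
Product: 18 [(2R,3S,4S)-2-(4-hydroxy-3-methoxyphenyl)-4-[(4-hydroxy-3-methoxyphenyl)methyl]oxolan-3-yl]methyl (2R)-2-methylbutanoate (target)
Conditions: TBAF (2.2 equiv), AcOH (2.5 equiv), THF, 0 °C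
Reagents that add atoms: none
Why: Fluoride-mediated desilylation of the two aryl silyl ethers, buffered with acetic acid so that the ester and the benzylic ether at C2 are not exposed to free phenoxide, should release the target.

## Compound list

1 | vanillin (4-hydroxy-3-methoxybenzaldehyde) | O=Cc1ccc(O)c(OC)c1 | starting material
2 | 3-methoxy-4-(triisopropylsilyloxy)benzaldehyde | O=Cc1ccc(O[Si](C(C)C)(C(C)C)C(C)C)c(OC)c1 | intermediate
3 | (4R)-4-benzyl-1,3-oxazolidin-2-one | O=C1N[C@H](Cc2ccccc2)CO1 | starting material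
4 | methyl 4-chloro-4-oxobutanoate | COC(=O)CCC(Cl)=O | starting material
5 | methyl 4-[(4R)-4-benzyl-2-oxo-1,3-oxazolidin-3-yl]-4-oxobutanoate | COC(=O)CCC(=O)N1[C@H](Cc2ccccc2)COC1=O | intermediate
6 | methyl (3R,4R)-3-{[(4R)-4-benzyl-2-oxo-1,3-oxazolidin-3-yl]carbonyl}-4-hydroxy-4-[3-methoxy-4-(triisopropylsilyloxy)phenyl]butanoate (syn-aldol adduct) | COC(=O)C[C@H]([C@@H](O)c1ccc(O[Si](C(C)C)(C(C)C)C(C)C)c(OC)c1)C(=O)N2[C@H](Cc3ccccc3)COC2=O | intermediate
7 | (4R)-4-benzyl-3-{[(2R,3R)-2-[3-methoxy-4-(triisopropylsilyloxy)phenyl]-5-oxooxolan-3-yl]carbonyl}-1,3-oxazolidin-2-one | O=C1O[C@@H](c2ccc(O[Si](C(C)C)(C(C)C)C(C)C)c(OC)c2)[C@H](C(=O)N3[C@H](Cc4ccccc4)COC3=O)C1 | intermediate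
8 | (4S,5R)-4-(hydroxymethyl)-5-[3-methoxy-4-(triisopropylsilyloxy)phenyl]oxolan-2-one | O=C1O[C@@H](c2ccc(O[Si](C(C)C)(C(C)C)C(C)C)c(OC)c2)[C@H](CO)C1 | intermediate
9 | 4-(dimethoxymethyl)-2-methoxy-1-(triisopropylsilyloxy)benzene | COC(OC)c1ccc(O[Si](C(C)C)(C(C)C)C(C)C)c(OC)c1 | intermediate
10 | (4S,5R)-4-({methoxy[3-methoxy-4-(triisopropylsilyloxy)phenyl]methoxy}methyl)-5-[3-methoxy-4-(triisopropylsilyloxy)phenyl]oxolan-2-one (both acetal epimers) | O=C1O[C@@H](c2ccc(O[Si](C(C)C)(C(C)C)C(C)C)c(OC)c2)[C@H](COC(OC)c3ccc(O[Si](C(C)C)(C(C)C)C(C)C)c(OC)c3)C1 | intermediate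
11 | (2R,3S)-2-aryl-3-{[methoxy(aryl)methoxy]methyl}-5-(trimethylsilyloxy)-2,3-dihydrofuran (silyl ketene acetal of 10) | C[Si](C)(C)OC1=C[C@@H](COC(OC)c2ccc(O[Si](C(C)C)(C(C)C)C(C)C)c(OC)c2)[C@H](c3ccc(O[Si](C(C)C)(C(C)C)C(C)C)c(OC)c3)O1 | intermediate
12 | E-oxocarbenium triflate formed from 11 by loss of methoxide | C[Si](C)(C)OC1=C[C@@H](C/[O+]=C/c2ccc(O[Si](C(C)C)(C(C)C)C(C)C)c(OC)c2)[C@H](c3ccc(O[Si](C(C)C)(C(C)C)C(C)C)c(OC)c3)O1.[O-]S(=O)(=O)C(F)(F)F | intermediate
13 | (3R,3aS,6R,6aR)-3,6-bis[3-methoxy-4-(triisopropylsilyloxy)phenyl]tetrahydro-1H,3H-furo[3,4-c]furan-1-one | O=C1O[C@@H](c2ccc(O[Si](C(C)C)(C(C)C)C(C)C)c(OC)c2)[C@@H]3CO[C@@H](c4ccc(O[Si](C(C)C)(C(C)C)C(C)C)c(OC)c4)[C@H]13 | intermediate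
14 | (2R,3R,4S)-2-[3-methoxy-4-(triisopropylsilyloxy)phenyl]-4-{[3-methoxy-4-(triisopropylsilyloxy)phenyl]methyl}oxolane-3-carboxylic acid | OC(=O)[C@@H]1[C@H](Cc2ccc(O[Si](C(C)C)(C(C)C)C(C)C)c(OC)c2)CO[C@H]1c3ccc(O[Si](C(C)C)(C(C)C)C(C)C)c(OC)c3 | intermediate
15 | [(2R,3S,4S)-2-[3-methoxy-4-(triisopropylsilyloxy)phenyl]-4-{[3-methoxy-4-(triisopropylsilyloxy)phenyl]methyl}oxolan-3-yl]methanol | OC[C@@H]1[C@H](Cc2ccc(O[Si](C(C)C)(C(C)C)C(C)C)c(OC)c2)CO[C@H]1c3ccc(O[Si](C(C)C)(C(C)C)C(C)C)c(OC)c3 | intermediate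
16 | (2R)-2-methylbutanoic acid | CC[C@@H](C)C(O)=O | starting material
17 | [(2R,3S,4S)-2-[3-methoxy-4-(triisopropylsilyloxy)phenyl]-4-{[3-methoxy-4-(triisopropylsilyloxy)phenyl]methyl}oxolan-3-yl]methyl (2R)-2-methylbutanoate | CC[C@@H](C)C(=O)OC[C@@H]1[C@H](Cc2ccc(O[Si](C(C)C)(C(C)C)C(C)C)c(OC)c2)CO[C@H]1c3ccc(O[Si](C(C)C)(C(C)C)C(C)C)c(OC)c3 | intermediate
18 | [(2R,3S,4S)-2-(4-hydroxy-3-methoxyphenyl)-4-[(4-hydroxy-3-methoxyphenyl)methyl]oxolan-3-yl]methyl (2R)-2-methylbutanoate | CC[C@@H](C)C(=O)OC[C@@H]1[C@H](Cc2ccc(O)c(OC)c2)CO[C@H]1c1ccc(O)c(OC)c1 | target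

## Step count and risks

Total step count: 11. Longest linear sequence: 9 steps (steps 1, 3, 4, 6, 7, 8, 9, 10, 11).

Steps most likely to fail:

Step 7 (key cyclisation). What may go wrong: poor exo/endo facial selectivity at C2, or ionisation of the benzylic lactone C–O bond and oligomerisation competing with ring closure. The fallback closes the oxolane by C–O instead of C–C bond formation (classical aldol/cyclodehydration chemistry); it sets out from 8 and comes back at 15. Hydrogenolysis of the benzylic lactone C–O bond of 8 (H2, Pd/C, EtOAc) should give (3S)-3-(hydroxymethyl)-4-arylbutanoic acid F1, which relactonises through its primary hydroxyl (cat. TsOH, toluene) to the (4S)-4-(arylmethyl)oxolan-2-one F2. Its lithium enolate (LDA, THF, −78 °C) should add to aldehyde 2 anti to the arylmethyl group to give the trans aldol lactone F3 (either carbinol epimer serves). LiBH4 reduces F3 to the triol F4, and camphorsulfonic acid in CH2Cl2 closes the oxolane by capture of the benzylic cation by the γ-hydroxyl under thermodynamic 2,3-trans control, giving 15.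

Step 8 (lactone hydrogenolysis). What may go wrong: over-reduction, that is hydrogenolysis of the benzylic C2–O bond of the oxolane together with or instead of the lactone C–O bond. The fallback uses radical deoxygenation instead of hydrogenolysis; it sets out from 13 and comes back at 17, so that steps 9 and 10 are not needed. LiBH4 (THF, 0 °C) reduces the lactone to the diol F5. DIC/DMAP with 16 (1 equiv, −20 °C) should acylate the primary hydroxyl selectively to give the hydroxy ester F6. 1,1'-Thiocarbonyldiimidazole (DMAP, CH2Cl2) converts the secondary benzylic hydroxyl into the imidazolylthiocarbonate F7, and Bu3SnH/AIBN (toluene, 80 °C, Barton–McCombie deoxygenation) removes it to give 17.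

Step 6 (mixed acetal). What may go wrong: disproportionation of the mixed acetal into the two symmetrical acetals, or its hydrolysis during isolation. The fallback uses irreversible O-alkylation instead of equilibrium acetal exchange; it sets out from 9 (with 8) and comes back at 10. Acetyl chloride (CH2Cl2, 0 °C) converts 9 into the α-chloro ether F8 with loss of methyl acetate, and F8 is used at once to alkylate the hydroxyl of 8 in the presence of iPr2NEt (CH2Cl2, −20 °C), giving 10.

Further compounds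

F1 | step 7 | (3S)-3-(hydroxymethyl)-4-[3-methoxy-4-(triisopropylsilyloxy)phenyl]butanoic acid | OC(=O)C[C@@H](CO)Cc1ccc(O[Si](C(C)C)(C(C)C)C(C)C)c(OC)c1
F2 | step 7 | (4S)-4-{[3-methoxy-4-(triisopropylsilyloxy)phenyl]methyl}oxolan-2-one | O=C1C[C@H](Cc2ccc(O[Si](C(C)C)(C(C)C)C(C)C)c(OC)c2)CO1
F3 | step 7 | (3R,4S)-3-{hydroxy[3-methoxy-4-(triisopropylsilyloxy)phenyl]methyl}-4-{[3-methoxy-4-(triisopropylsilyloxy)phenyl]methyl}oxolan-2-one (carbinol epimers) | O=C1OC[C@@H](Cc2ccc(O[Si](C(C)C)(C(C)C)C(C)C)c(OC)c2)[C@@H]1C(O)c3ccc(O[Si](C(C)C)(C(C)C)C(C)C)c(OC)c3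
F4 | step 7 | (2S,3S)-2-{hydroxy[3-methoxy-4-(triisopropylsilyloxy)phenyl]methyl}-3-{[3-methoxy-4-(triisopropylsilyloxy)phenyl]methyl}butane-1,4-diol (carbinol epimers) | OC[C@@H](C(O)c1ccc(O[Si](C(C)C)(C(C)C)C(C)C)c(OC)c1)[C@@H](CO)Cc2ccc(O[Si](C(C)C)(C(C)C)C(C)C)c(OC)c2
F5 | step 8 | [(2R,3S,4S)-4-{(R)-hydroxy[3-methoxy-4-(triisopropylsilyloxy)phenyl]methyl}-2-[3-methoxy-4-(triisopropylsilyloxy)phenyl]oxolan-3-yl]methanol | OC[C@@H]1[C@H]([C@@H](O)c2ccc(O[Si](C(C)C)(C(C)C)C(C)C)c(OC)c2)CO[C@H]1c3ccc(O[Si](C(C)C)(C(C)C)C(C)C)c(OC)c3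
F6 | step 8 | [(2R,3S,4S)-4-{(R)-hydroxy[3-methoxy-4-(triisopropylsilyloxy)phenyl]methyl}-2-[3-methoxy-4-(triisopropylsilyloxy)phenyl]oxolan-3-yl]methyl (2R)-2-methylbutanoate | CC[C@@H](C)C(=O)OC[C@@H]1[C@H]([C@@H](O)c2ccc(O[Si](C(C)C)(C(C)C)C(C)C)c(OC)c2)CO[C@H]1c3ccc(O[Si](C(C)C)(C(C)C)C(C)C)c(OC)c3
F7 | step 8 | [(2R,3S,4S)-4-{(R)-[(1H-imidazol-1-ylcarbonothioyl)oxy][3-methoxy-4-(triisopropylsilyloxy)phenyl]methyl}-2-[3-methoxy-4-(triisopropylsilyloxy)phenyl]oxolan-3-yl]methyl (2R)-2-methylbutanoate | CC[C@@H](C)C(=O)OC[C@@H]1[C@H]([C@@H](OC(=S)n2ccnc2)c3ccc(O[Si](C(C)C)(C(C)C)C(C)C)c(OC)c3)CO[C@H]1c4ccc(O[Si](C(C)C)(C(C)C)C(C)C)c(OC)c4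
F8 | step 6 | 4-[chloro(methoxy)methyl]-2-methoxy-1-(triisopropylsilyloxy)benzene (racemic) | COC(Cl)c1ccc(O[Si](C(C)C)(C(C)C)C(C)C)c(OC)c1
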